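## Retrosynthetic overview

1. Target 36 ⇐ 34: the 1,2-dioxolan-3-ol is made last, by vinylogous autoxidation of the lower-half enone and peroxy-hemiketalisation.
2. 34 ⇐ 32 + 33: endo Diels–Alder reaction of a 5-acetoxycyclopentadiene (upper guaiane) with a cyclopentadienone (lower guaiane), both unmasked in one flask from tertiary alcohols 31 and 19. The norbornene and the vicinal quaternary carbons are formed here.
3. 19 ⇐ 16: the seven-membered ring of the lower half is closed by a Pd-catalysed C6–C7 coupling of a vinylogous enolate with a vinyl bromide (key C–C bond).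
4. 31 ⇐ 26: the seven-membered ring of the upper half is closed by Ru ring-closing metathesis after a Ni/Cr aldehyde–vinyl bromide coupling; one hydride step then sets C2 and C7.
5. Both halves ⇐ 10 ⇐ 1 + 2: organocatalytic Michael addition of cyclopentane-1,3-dione to crotonaldehyde sets C10; Stork–Danheiser chemistry builds the five-membered rings first.

Assumption and convention: positions use guaiane numbering within each C15 half (upper = acetate half, lower = peroxide half); the two epimerisable centres of the target (upper C7 and the peroxy-hemiketal carbon) are taken as the thermodynamically preferred ones; centres carried as epimer mixtures and destroyed later are left unspecified in the SMILES.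

## Route

Step 1
Reactants: 1 cyclopentane-1,3-dione; 2 (E)-but-2-enal
Product: 4 (4R)-2-hydroxy-4-methyl-3,4,6,7-tetrahydrocyclopenta[b]pyran-5(2H)-one (lactol, anomer mixture), via 2-[(2R)-4-oxobutan-2-yl]cyclopentane-1,3-dione 3 (not isolated)
Conditions: (S)-α,α-diphenylprolinol TMS ether (10 mol%), PhCO2H (10 mol%), CH2Cl2, 0 °C → rt
Reagents that add atoms: none
Why: Iminium-catalysed (Jørgensen–Hayashi) Michael addition of the 1,3-dione to the enal and spontaneous hemiacetalisation; the catalyst shields one face of the (E)-iminium ion so that the methyl-bearing carbon (C10 of both halves) is formed R.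

Step 2
Reactants: 4
Product: 5 (4R)-2-methoxy-4-methyl-3,4,6,7-tetrahydrocyclopenta[b]pyran-5(2H)-one (anomer mixture)
Conditions: MeOH, PPTS (cat.), 3 Å MS, rt
Reagents that add atoms: methanol (CO)
Why: Fischer-type acetalisation of the lactol; the product is both a vinylogous ester and a masked aldehyde, and no permanent stereocentre is formed.

Step 3
Reactants: 5
Product: 7 (4R)-2-methoxy-4,6-dimethyl-3,4,6,7-tetrahydrocyclopenta[b]pyran-5(2H)-one (epimers at C2 and C6), via lithium enolate of 5 6 (not isolated)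
Conditions: LDA, THF, −78 °C; MeI, −78 → −20 °C
Reagents that add atoms: iodomethane (CI)
Why: Kinetic α′-deprotonation and C-methylation of the vinylogous ester (Stork–Danheiser alkylation) at the only CH2 next to the carbonyl, which places the future C4 methyl; the new centre is unselective and is later destroyed.

Step 4
Reactants: 7
Product: 10 (4R)-6-[(tert-butyldimethylsilyl)oxy]-2-methoxy-4,6-dimethyl-3,4,6,7-tetrahydrocyclopenta[b]pyran-5(2H)-one (epimers at C2 and C6), via potassium enolate of 7 8 (not isolated), via potassium alkoxide of the 6-hydroxy ketone 9 (not isolated)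
Conditions: KHMDS, THF, −78 → −40 °C; 2-(phenylsulfonyl)-3-phenyloxaziridine, −78 °C; then TBSOTf, −78 → 0 °C
Reagents that add atoms: 2-(phenylsulfonyl)-3-phenyloxaziridine (O=S(=O)(c1ccccc1)N1OC1c1ccccc1); tert-butyldimethylsilyl triflate (CC(C)(C)[Si](C)(C)OS(=O)(=O)C(F)(F)F)
Why: Davis α-hydroxylation of the only enolate that can form, then O-silylation in the same flask; this C–O bond is the later leaving group for diene and dienone formation, and the epimer mixture converges when the carbon becomes sp2 in step 19.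

Step 5
Reactants: 10
Product: 12 (3R)-3-{3-[(tert-butyldimethylsilyl)oxy]-2,3-dimethyl-5-oxocyclopent-1-en-1-yl}butanal (ring C3 epimers), via lithium alkoxide of the 5-methyl carbinol (1,2-adduct of 10) 11 (not isolated)
Conditions: MeLi, THF, −78 °C; then 1 M HCl, THF, 0 °C
Reagents that add atoms: methyllithium ([Li]C); water (O)
Why: Stork–Danheiser transposition: 1,2-addition to the vinylogous ester carbonyl, then acid expels water and hydrolyses the cyclic enol ether/acetal, giving the 3-methyl enone (the methyl is C6) and unveiling the aldehyde (C8); no new stereocentre.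

Step 6
Reactants: 12
Product: 13 4-[(tert-butyldimethylsilyl)oxy]-2-[(2R)-4-hydroxy-6-methylhept-5-en-2-yl]-3,4-dimethylcyclopent-2-en-1-one (carbinol and C4 epimers)
Conditions: 2-methylprop-1-enylmagnesium bromide, THF, −78 °C; then H2O
Reagents that add atoms: 2-methylprop-1-enylmagnesium bromide (CC(C)=C[Mg]Br)
Why: Grignard addition, chemoselective for the aldehyde over the hindered, tetrasubstituted enone at −78 °C; the carbinol centre is oxidised away in the next step.

Step 7
Reactants: 13
Product: 14 4-[(tert-butyldimethylsilyl)oxy]-3,4-dimethyl-2-[(2R)-6-methyl-4-oxohept-5-en-2-yl]cyclopent-2-en-1-one (C4 epimers)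
Conditions: Dess–Martin periodinane, CH2Cl2, rt
Reagents that add atoms: none
Why: Dess–Martin oxidation of the allylic alcohol to the β,β-dimethyl enone under neutral conditions that leave the silyl ether and the ring enone untouched.

Step 8
Reactants: 14
Product: 16 2-[(2R)-5-bromo-6-methyl-4-oxohept-5-en-2-yl]-4-[(tert-butyldimethylsilyl)oxy]-3,4-dimethylcyclopent-2-en-1-one (C4 epimers), via the 5,6-dibromo-6-methyl-4-oxoheptan-2-yl dibromide 15 (not isolated)
Conditions: Br2, CH2Cl2, −20 °C; then Et3N, 0 °C → rt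
Reagents that add atoms: bromine (BrBr)
Why: Bromination–dehydrobromination of the trisubstituted side-chain enone gives the α-bromoenone; the tetrasubstituted, electron-poor ring enone does not add bromine under these conditions.

Step 9
Reactants: 16
Product: 18 (8R)-3-[(tert-butyldimethylsilyl)oxy]-3,8-dimethyl-5-(propan-2-ylidene)-2,3,4,5,7,8-hexahydroazulene-1,6-dione (C3 epimers), via caesium dienolate of 16 17 (not isolated)
Conditions: Pd2(dba)3 (5 mol%), P(t-Bu)3·HBF4 (12 mol%), Cs2CO3 (2.2 equiv), toluene (5 mM), 60 °C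
Reagents that add atoms: none
Why: Proposed new method: Pd-catalysed intramolecular vinylogous (γ) alkenylation of an enone — Pd(0) inserts into the activated C(sp2)–Br bond of the α-bromoenone, Cs2CO3 forms the only extended dienolate available (C4 is quaternary, so the C6 methyl is the sole γ-position), the dienolate binds Pd through its unhindered CH2 terminus because reductive elimination at the α-carbon would have to join a fully substituted sp3 carbon to a tetrasubstituted vinyl carbon, and C–C reductive elimination forms C6–C7 and closes the seven-membered ring with the ring enone restored; the closest known reaction types are the Pd-catalysed intermolecular γ-arylation of α,β-unsaturated ketones through dienolates and the intramolecular α-alkenylation of ketones with vinyl halides; no stereocentre is formed.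

Step 10
Reactants: 18
Product: 19 (8R)-3-hydroxy-3,8-dimethyl-5-(propan-2-ylidene)-2,3,4,5,7,8-hexahydroazulene-1,6-dione (C3 epimers)
Conditions: HF·pyridine, THF, 0 °C → rt
Reagents that add atoms: none
Why: Desilylation with buffered HF frees the tertiary β-hydroxy ketone without base, so no premature E1cB elimination to the cyclopentadienone occurs.

Step 11
Reactants: 10
Product: 21 (3R)-3-{3-[(tert-butyldimethylsilyl)oxy]-2-ethenyl-3-methyl-5-oxocyclopent-1-en-1-yl}butanal (ring C3 epimers), via bromomagnesium alkoxide of the 5-ethenyl carbinol (1,2-adduct of 10) 20 (not isolated)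
Conditions: vinylmagnesium bromide, THF, −78 → 0 °C; then 1 M HCl, THF, 0 °C
Reagents that add atoms: vinylmagnesium bromide (C=C[Mg]Br); water (O)
Why: Stork–Danheiser transposition as in step 5, here with a vinyl nucleophile, gives the 3-vinyl enone (the inner vinyl carbon is C6) and the free aldehyde; no new stereocentre.

Step 12
Reactants: 22 3-methylbut-1-yne
Product: 24 2-bromo-3-methylbut-1-ene, via (Z)-9-(2-bromo-3-methylbut-1-en-1-yl)-9-borabicyclo[3.3.1]nonane 23 (not isolated)
Conditions: B-bromo-9-BBN, CH2Cl2, 0 °C; then AcOH, 0 °C → rt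
Reagents that add atoms: B-bromo-9-borabicyclo[3.3.1]nonane (BrB1C2CCCC1CCC2)
Why: Markovnikov syn-bromoboration of the terminal alkyne followed by protodeboronation gives the 2-bromo-1-alkene regioselectively.

Step 13
Reactants: 21; 24
Product: 25 4-[(tert-butyldimethylsilyl)oxy]-3-ethenyl-2-[(2R)-4-hydroxy-6-methyl-5-methylideneheptan-2-yl]-4-methylcyclopent-2-en-1-one (carbinol and C4 epimers)
Conditions: CrCl2 (4 equiv), NiCl2 (2 mol%), DMF, rt; then H2O
Reagents that add atoms: none
Why: Nozaki–Hiyama–Kishi coupling (Ni-catalysed, Cr-mediated) adds the vinyl bromide to the aldehyde only, leaving the dienone untouched; the carbinol centre is oxidised next.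

Step 14
Reactants: 25
Product: 26 4-[(tert-butyldimethylsilyl)oxy]-3-ethenyl-4-methyl-2-[(2R)-6-methyl-5-methylidene-4-oxoheptan-2-yl]cyclopent-2-en-1-one (C4 epimers)
Conditions: Dess–Martin periodinane, CH2Cl2, rt
Reagents that add atoms: none
Why: Dess–Martin oxidation gives the α-methylene ketone without isomerising the 1,1-disubstituted olefin.

Step 15
Reactants: 26
Product: 27 (8R)-3-[(tert-butyldimethylsilyl)oxy]-3,8-dimethyl-5-(propan-2-yl)-2,3,7,8-tetrahydroazulene-1,6-dione (C3 epimers)
Conditions: Hoveyda–Grubbs II (10 mol%), toluene (5 mM), 80 °C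
Reagents that add atoms: none
Why: Ring-closing olefin metathesis between the terminal vinyl group and the 1,1-disubstituted enone olefin releases ethene and closes the seven-membered ring as the trisubstituted C6=C7 alkene; no stereocentre is formed.

Step 16
Reactants: 27
Product: 29 (1S,5S,8R)-3-[(tert-butyldimethylsilyl)oxy]-1-hydroxy-3,8-dimethyl-5-(propan-2-yl)-2,3,4,5,7,8-hexahydroazulen-6(1H)-one (C3 epimers), via lithium C8 enolate of the 6,7-dihydro compound 28 (not isolated)
Conditions: L-Selectride (2.4 equiv), THF, −78 °C; then H2O, −78 °C → rt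
Reagents that add atoms: none
Why: Conjugate (1,4) reduction at the only unsubstituted β-carbon (C6) gives the C8 enolate, which is thereby protected while a second equivalent reduces the ring ketone 1,2; hydride adds to C2 and the proton adds to C7 from the face opposite the pseudoaxial C10 methyl, so the C2 hydroxyl and the C7 isopropyl both end cis to that methyl.

Step 17
Reactants: 29
Product: 30 (1S,5S,8R)-3-[(tert-butyldimethylsilyl)oxy]-3,8-dimethyl-6-oxo-5-(propan-2-yl)-1,2,3,4,5,6,7,8-octahydroazulen-1-yl acetate (C3 epimers)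
Conditions: Ac2O, pyridine, DMAP (cat.), CH2Cl2, 0 °C
Reagents that add atoms: acetic anhydride (CC(=O)OC(C)=O)
Why: Standard O-acylation of the secondary allylic alcohol with retention; the acetate of the target is in place from here on.

Step 18
Reactants: 30
Product: 31 (1S,5S,8R)-3-hydroxy-3,8-dimethyl-6-oxo-5-(propan-2-yl)-1,2,3,4,5,6,7,8-octahydroazulen-1-yl acetate (C3 epimers)
Conditions: HF·pyridine, THF, 0 °C → rt
Reagents that add atoms: none
Why: HF-mediated desilylation frees the tertiary allylic alcohol while the allylic acetate and the α-stereocentre of the ketone survive the weakly acidic medium.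

Step 19
Reactants: 31; 19
Product: 34 endo Diels–Alder adduct (bonds upper C1–lower C4 and upper C3–lower C3; acetate syn to the norbornene C4=C5; lower half 2,8-dioxo-1(5),7(11)-diene), via (1S,5S,8R)-3,8-dimethyl-6-oxo-5-(propan-2-yl)-1,4,5,6,7,8-hexahydroazulen-1-yl acetate 32 (not isolated), via (8R)-3,8-dimethyl-5-(propan-2-ylidene)-4,5,7,8-tetrahydroazulene-1,6-dione 33 (not isolated)
Conditions: 31 (1.5 equiv), Martin sulfurane (1.6 equiv), CH2Cl2, −40 °C; then 19 (1.0 equiv) and Martin sulfurane (1.2 equiv) added slowly, −40 → 0 °C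
Reagents that add atoms: none
Why: Martin sulfurane dehydrates both tertiary alcohols (E1 for the allylic carbinol, E1cB-type for the β-hydroxy ketone) to the 5-acetoxycyclopentadiene 32 and the cyclopentadienone 33, which combine in an endo Diels–Alder reaction. The two unsubstituted CH termini bond first, as in cyclopentadienone dimerisations, which puts the methyl-bearing C4 of 33 on C1 of 32. Each partner is attacked on the face opposite its pseudoaxial C10 methyl; for 32 this is also the face opposite the acetate, which avoids the exo methyl of the dienophile. The endo transition state places the enone ring under the diene, and the four new stereocentres follow.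

Step 20
Reactants: 34
Product: 36 target CNP0317907.1, via the C11 hydroperoxide of 34 (lower half C6=C7, C8 ketone) 35 (not isolated)
Conditions: DBU (1 equiv), O2 (1 atm), MeCN, 0 °C → rt
Reagents that add atoms: dioxygen (O=O)
Why: Autoxidation of an extended enolate: DBU removes the doubly activated lower-half C6–H (γ to the C2 enone, allylic to the isopropylidene), O2 is captured at the tertiary terminus C11 with restoration of full conjugation, and the hydroperoxide adds to the adjacent C8 ketone to give the 1,2-dioxolan-3-ol, whose hemiketal carbon equilibrates by ring–chain tautomerism.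

## Compound list

1 | cyclopentane-1,3-dione | O=C1CCC(=O)C1 | starting material
2 | (E)-but-2-enal | C/C=C/C=O | starting material
3 | 2-[(2R)-4-oxobutan-2-yl]cyclopentane-1,3-dione | O=C1CCC(=O)C1[C@H](C)CC=O | intermediate
4 | (4R)-2-hydroxy-4-methyl-3,4,6,7-tetrahydrocyclopenta[b]pyran-5(2H)-one (anomers) | O=C1CCC2=C1[C@H](C)CC(O)O2 | intermediate
5 | (4R)-2-methoxy-4-methyl-3,4,6,7-tetrahydrocyclopenta[b]pyran-5(2H)-one (anomers) | O=C1CCC2=C1[C@H](C)CC(OC)O2 | intermediate
6 | lithium enolate of 5 (O–Li on C5, C5=C6) | [Li]OC1=CCC2=C1[C@H](C)CC(OC)O2 | intermediate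
7 | (4R)-2-methoxy-4,6-dimethyl-3,4,6,7-tetrahydrocyclopenta[b]pyran-5(2H)-one (C2, C6 epimers) | O=C1C(C)CC2=C1[C@H](C)CC(OC)O2 | intermediate
8 | potassium enolate of 7 (O–K on C5, C5=C6) | [K]OC1=C(C)CC2=C1[C@H](C)CC(OC)O2 | intermediate
9 | potassium alkoxide of (4R)-6-hydroxy-2-methoxy-4,6-dimethyl-3,4,6,7-tetrahydrocyclopenta[b]pyran-5(2H)-one | O=C1C(C)(O[K])CC2=C1[C@H](C)CC(OC)O2 | intermediate
10 | (4R)-6-[(tert-butyldimethylsilyl)oxy]-2-methoxy-4,6-dimethyl-3,4,6,7-tetrahydrocyclopenta[b]pyran-5(2H)-one (C2, C6 epimers) | O=C1C(C)(O[Si](C)(C)C(C)(C)C)CC2=C1[C@H](C)CC(OC)O2 | intermediate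
11 | lithium alkoxide of the 5-hydroxy-5-methyl 1,2-adduct of 10 | [Li]OC1(C)C(C)(O[Si](C)(C)C(C)(C)C)CC2=C1[C@H](C)CC(OC)O2 | intermediate
12 | (3R)-3-{3-[(tert-butyldimethylsilyl)oxy]-2,3-dimethyl-5-oxocyclopent-1-en-1-yl}butanal | O=C1CC(C)(O[Si](C)(C)C(C)(C)C)C(C)=C1[C@H](C)CC=O | intermediate
13 | 4-[(tert-butyldimethylsilyl)oxy]-2-[(2R)-4-hydroxy-6-methylhept-5-en-2-yl]-3,4-dimethylcyclopent-2-en-1-one | O=C1CC(C)(O[Si](C)(C)C(C)(C)C)C(C)=C1[C@H](C)CC(O)C=C(C)C | intermediate
14 | 4-[(tert-butyldimethylsilyl)oxy]-3,4-dimethyl-2-[(2R)-6-methyl-4-oxohept-5-en-2-yl]cyclopent-2-en-1-one | O=C1CC(C)(O[Si](C)(C)C(C)(C)C)C(C)=C1[C@H](C)CC(=O)C=C(C)C | intermediate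
15 | 4-[(tert-butyldimethylsilyl)oxy]-2-[(2R)-5,6-dibromo-6-methyl-4-oxoheptan-2-yl]-3,4-dimethylcyclopent-2-en-1-one | O=C1CC(C)(O[Si](C)(C)C(C)(C)C)C(C)=C1[C@H](C)CC(=O)C(Br)C(C)(C)Br | intermediate
16 | 2-[(2R)-5-bromo-6-methyl-4-oxohept-5-en-2-yl]-4-[(tert-butyldimethylsilyl)oxy]-3,4-dimethylcyclopent-2-en-1-one | O=C1CC(C)(O[Si](C)(C)C(C)(C)C)C(C)=C1[C@H](C)CC(=O)C(Br)=C(C)C | intermediate
17 | caesium dienolate of 16 (O–Cs on C2, C2=C1, exocyclic C5=CH2) | [Cs]OC1=C([C@H](C)CC(=O)C(Br)=C(C)C)C(=C)C(C)(O[Si](C)(C)C(C)(C)C)C1 | intermediate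
18 | (8R)-3-[(tert-butyldimethylsilyl)oxy]-3,8-dimethyl-5-(propan-2-ylidene)-2,3,4,5,7,8-hexahydroazulene-1,6-dione | O=C1CC(C)(O[Si](C)(C)C(C)(C)C)C2=C1[C@H](C)CC(=O)C(=C(C)C)C2 | intermediate
19 | (8R)-3-hydroxy-3,8-dimethyl-5-(propan-2-ylidene)-2,3,4,5,7,8-hexahydroazulene-1,6-dione | O=C1CC(C)(O)C2=C1[C@H](C)CC(=O)C(=C(C)C)C2 | intermediate
20 | bromomagnesium alkoxide of the 5-ethenyl-5-hydroxy 1,2-adduct of 10 | Br[Mg]OC1(C=C)C(C)(O[Si](C)(C)C(C)(C)C)CC2=C1[C@H](C)CC(OC)O2 | intermediate
21 | (3R)-3-{3-[(tert-butyldimethylsilyl)oxy]-2-ethenyl-3-methyl-5-oxocyclopent-1-en-1-yl}butanal | O=C1CC(C)(O[Si](C)(C)C(C)(C)C)C(C=C)=C1[C@H](C)CC=O | intermediate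
22 | 3-methylbut-1-yne | CC(C)C#C | starting material
23 | (Z)-9-(2-bromo-3-methylbut-1-en-1-yl)-9-borabicyclo[3.3.1]nonane | Br/C(C(C)C)=C\B1C2CCCC1CCC2 | intermediate
24 | 2-bromo-3-methylbut-1-ene | C=C(Br)C(C)C | intermediate
25 | 4-[(tert-butyldimethylsilyl)oxy]-3-ethenyl-2-[(2R)-4-hydroxy-6-methyl-5-methylideneheptan-2-yl]-4-methylcyclopent-2-en-1-one | O=C1CC(C)(O[Si](C)(C)C(C)(C)C)C(C=C)=C1[C@H](C)CC(O)C(=C)C(C)C | intermediate
26 | 4-[(tert-butyldimethylsilyl)oxy]-3-ethenyl-4-methyl-2-[(2R)-6-methyl-5-methylidene-4-oxoheptan-2-yl]cyclopent-2-en-1-one | O=C1CC(C)(O[Si](C)(C)C(C)(C)C)C(C=C)=C1[C@H](C)CC(=O)C(=C)C(C)C | intermediate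
27 | (8R)-3-[(tert-butyldimethylsilyl)oxy]-3,8-dimethyl-5-(propan-2-yl)-2,3,7,8-tetrahydroazulene-1,6-dione | O=C1CC(C)(O[Si](C)(C)C(C)(C)C)C2=C1[C@H](C)CC(=O)C(C(C)C)=C2 | intermediate
28 | lithium enolate (O–Li on azulene C6, C5=C6) of the 4,5-dihydro derivative of 27 | O=C1CC(C)(O[Si](C)(C)C(C)(C)C)C2=C1[C@H](C)CC(O[Li])=C(C(C)C)C2 | intermediate
29 | (1S,5S,8R)-3-[(tert-butyldimethylsilyl)oxy]-1-hydroxy-3,8-dimethyl-5-(propan-2-yl)-2,3,4,5,7,8-hexahydroazulen-6(1H)-one | O[C@H]1CC(C)(O[Si](C)(C)C(C)(C)C)C2=C1[C@H](C)CC(=O)[C@H](C(C)C)C2 | intermediate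
30 | (1S,5S,8R)-3-[(tert-butyldimethylsilyl)oxy]-3,8-dimethyl-6-oxo-5-(propan-2-yl)-1,2,3,4,5,6,7,8-octahydroazulen-1-yl acetate | CC(=O)O[C@H]1CC(C)(O[Si](C)(C)C(C)(C)C)C2=C1[C@H](C)CC(=O)[C@H](C(C)C)C2 | intermediate
31 | (1S,5S,8R)-3-hydroxy-3,8-dimethyl-6-oxo-5-(propan-2-yl)-1,2,3,4,5,6,7,8-octahydroazulen-1-yl acetate | CC(=O)O[C@H]1CC(C)(O)C2=C1[C@H](C)CC(=O)[C@H](C(C)C)C2 | intermediate
32 | (1S,5S,8R)-3,8-dimethyl-6-oxo-5-(propan-2-yl)-1,4,5,6,7,8-hexahydroazulen-1-yl acetate | CC(=O)O[C@H]1C=C(C)C2=C1[C@H](C)CC(=O)[C@H](C(C)C)C2 | intermediate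
33 | (8R)-3,8-dimethyl-5-(propan-2-ylidene)-4,5,7,8-tetrahydroazulene-1,6-dione | O=C1C=C(C)C2=C1[C@H](C)CC(=O)C(=C(C)C)C2 | intermediate
34 | endo Diels–Alder adduct of 32 and 33 (all carbon stereocentres as in the target; lower half with C8 ketone and C7 isopropylidene) | CC(=O)O[C@H]1[C@H]2C(C)=C3C[C@@H](C(C)C)C(=O)C[C@@H](C)[C@]31[C@]1(C)C3=C(C(=O)[C@H]21)[C@H](C)CC(=O)C(=C(C)C)C3 | intermediate
35 | C11 hydroperoxide of 34 (lower half: C6=C7, C11(Me)2–OOH, C8 ketone) | CC(=O)O[C@H]1[C@H]2C(C)=C3C[C@@H](C(C)C)C(=O)C[C@@H](C)[C@]31[C@]1(C)C3=C(C(=O)[C@H]21)[C@H](C)CC(=O)C(C(C)(C)OO)=C3 | intermediate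
36 | CNP0317907.1 | CC(=O)O[C@H]1[C@H]2C(C)=C3C[C@@H](C(C)C)C(=O)C[C@@H](C)[C@]31[C@]1(C)C3=C(C(=O)[C@H]21)[C@H](C)C[C@@]1(O)OOC(C)(C)C1=C3 | target

## Step count and risks

Total step count: 20. Longest linear sequence: 13 (steps 1–4, 11, 13–20). The lower-half branch (steps 5–10) and the bromoalkene (step 12) run in parallel.

**Step 9 (proposed Pd-catalysed γ-alkenylation).** It may fail by C–C bond formation at the α-carbon (spiro five-membered ring), by Heck-type insertion into the ring enone, or by base-induced loss of the silyloxy group. Base-induced isomerisation of 18 to its C6=C7 isomer would be harmless, since both isomers give the same extended enolate in step 20. The fallback uses only known chemistry and sets out from 27, the metathesis product of the other branch. HF·pyridine gives (8R)-3-hydroxy-3,8-dimethyl-5-(propan-2-yl)-2,3,7,8-tetrahydroazulene-1,6-dione F1, which takes the place of 19 in step 19. Martin sulfurane converts it into the cyclopentadienone (8R)-3,8-dimethyl-5-(propan-2-yl)-7,8-dihydroazulene-1,6-dione F2, and endo Diels–Alder reaction with diene 32 gives the double-bond isomer of 34 that has C6=C7 and an isopropyl group in the lower half F3. Under the conditions of step 20, deprotonation of the isopropyl C–H of F3 gives the same extended enolate as 34, so the fallback comes back to the route at hydroperoxide 35 and ends at 36.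

**Step 19 (double dehydration and cross Diels–Alder).** Risks are the regiochemistry of the dehydration of 31, a 1,5-hydrogen shift in 32, self-dimerisation of 33, and the preference of simple 5-acetoxycyclopentadienes for attack syn to the acetate. The fallback replaces the acetate by a large silyl ether during the cycloaddition and sets out from 29. HF·pyridine gives the diol (1S,5S,8R)-1,3-dihydroxy-3,8-dimethyl-5-(propan-2-yl)-2,3,4,5,7,8-hexahydroazulen-6(1H)-one F4, and TBDPSCl/imidazole silylates only the secondary hydroxyl to give the 1-O-tert-butyldiphenylsilyl ether of that diol F5. F5 and 19 with Martin sulfurane give, through the 1-(tert-butyldiphenylsilyloxy) diene analogue of 32 F6, the silyl ether analogue of 34 F7, in which the bulky group enforces attack anti to oxygen. TBAF/AcOH gives the free C2 alcohol of 34 F8, and Ac2O/pyridine/DMAP returns the route to 34.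

**Step 20 (autoxidation and peroxy-hemiketalisation).** Risks are oxygenation at C1 or C6 instead of C11, and competing oxidation next to the upper-half ketone. The fallback replaces triplet oxygen by two polar steps and sets out from 34. DBU and CBr4 (a positive-bromine donor that does not attack the norbornene alkene) brominate the same extended enolate at C11 to give the tertiary allylic bromide of 34 with C6=C7 F9. Silver trifluoroacetate and anhydrous H2O2 in ether then displace bromide (silver-assisted perhydrolysis) to give hydroperoxide 35, which closes to 36 as in the main route.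

## Further compounds

F1 | step 9 | (8R)-3-hydroxy-3,8-dimethyl-5-(propan-2-yl)-2,3,7,8-tetrahydroazulene-1,6-dione | O=C1CC(C)(O)C2=C1[C@H](C)CC(=O)C(C(C)C)=C2
F2 | step 9 | (8R)-3,8-dimethyl-5-(propan-2-yl)-7,8-dihydroazulene-1,6-dione | O=C1C=C(C)C2=C1[C@H](C)CC(=O)C(C(C)C)=C2
F3 | step 9 | double-bond isomer of 34 (lower half C6=C7, C7 isopropyl) | CC(=O)O[C@H]1[C@H]2C(C)=C3C[C@@H](C(C)C)C(=O)C[C@@H](C)[C@]31[C@]1(C)C3=C(C(=O)[C@H]21)[C@H](C)CC(=O)C(C(C)C)=C3
F4 | step 19 | (1S,5S,8R)-1,3-dihydroxy-3,8-dimethyl-5-(propan-2-yl)-2,3,4,5,7,8-hexahydroazulen-6(1H)-one | O[C@H]1CC(C)(O)C2=C1[C@H](C)CC(=O)[C@H](C(C)C)C2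
F5 | step 19 | (1S,5S,8R)-1-[(tert-butyldiphenylsilyl)oxy]-3-hydroxy-3,8-dimethyl-5-(propan-2-yl)-2,3,4,5,7,8-hexahydroazulen-6(1H)-one | CC(C)(C)[Si](O[C@H]1CC(C)(O)C2=C1[C@H](C)CC(=O)[C@H](C(C)C)C2)(c1ccccc1)c1ccccc1
F6 | step 19 | (1S,5S,8R)-1-[(tert-butyldiphenylsilyl)oxy]-3,8-dimethyl-5-(propan-2-yl)-4,5,7,8-tetrahydroazulen-6(1H)-one | CC(C)(C)[Si](O[C@H]1C=C(C)C2=C1[C@H](C)CC(=O)[C@H](C(C)C)C2)(c1ccccc1)c1ccccc1
F7 | step 19 | tert-butyldiphenylsilyl ether analogue of 34 (OSi in place of OAc) | CC(C)(C)[Si](O[C@H]1[C@H]2C(C)=C3C[C@@H](C(C)C)C(=O)C[C@@H](C)[C@]31[C@]1(C)C3=C(C(=O)[C@H]21)[C@H](C)CC(=O)C(=C(C)C)C3)(c1ccccc1)c1ccccc1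
F8 | step 19 | deacetyl 34 (free C2 alcohol) | O[C@H]1[C@H]2C(C)=C3C[C@@H](C(C)C)C(=O)C[C@@H](C)[C@]31[C@]1(C)C3=C(C(=O)[C@H]21)[C@H](C)CC(=O)C(=C(C)C)C3
F9 | step 20 | C11 bromide of 34 (lower half C6=C7, C11(Me)2–Br) | CC(=O)O[C@H]1[C@H]2C(C)=C3C[C@@H](C(C)C)C(=O)C[C@@H](C)[C@]31[C@]1(C)C3=C(C(=O)[C@H]21)[C@H](C)CC(=O)C(C(C)(C)Br)=C3
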